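Compound numbers 1–33 are those of the steps and the compound list below. Labdane numbering is used for every ring compound: C1–C10 form the decalin (C18 and C19 on C4, C20 on C10), C17 is the methyl on C8, and C11–C16 are the chain on C9. α is the face of H‑5, β the face of C20.

## The problem

Target 33 is (13Z)-6β-acetoxylabda-8,13-diene-7α,15-diol with the (5S,6S,7S,10S) configuration. Its trans-fused decalin carries two quaternary carbons (C4 and C10), and ring B is substituted at every position. C6 bears an axial β-acetate wedged between the axial methyls C19 and C20, C7 an axial allylic α-hydroxyl, and C8=C9 is tetrasubstituted, with C9 carrying a chain that ends in a (Z)-trisubstituted allylic alcohol. The four stereocentres C5, C6, C7 and C10 are contiguous. C5 and C10 fix the shape of the bicycle, and once they are in place the β-methyl groups screen the β-face of ring B, so external reagents arrive from the α-face. This delivers the 7α-oxygen directly, but the 6β-oxygen, anti to it, cannot come from a syn-dihydroxylation alone; it must come from a C6 carbonyl reduced from the α-face. The two secondary oxygens must also be told apart, with the acetate on the more hindered one. The allylic C7–O bond beside a tetrasubstituted alkene (ionisation, allylic transposition), the acetate (hydrolysis) and the Z-allylic alcohol (isomerisation) rule out strong acid or base late in the route. The enabling feature is that ring B is a six-membered ring bounded by C5 and the quaternary C10. With its unsaturation placed at C6=C7, the two carbons that bear oxygen, rings A and B become the adduct of an intramolecular Diels–Alder reaction between a C5=C6–C7=C8 diene and a C9=C10 dienophile activated by the C11 carbonyl, forming C5–C10 and C8–C9.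

## Retrosynthesis

Target 33 is first simplified to its bis-silyl ether 32 and cut at C12–C13. This gives the oxygenated bicycle 26, which ends in a C11=C12 vinyl group, and the four-carbon (Z)-iodoalkene 30. In the forward sense the vinyl group is hydroborated to the primary borane 31 and coupled with 30 with retention of alkene geometry. The neighbouring cut at C11–C12 would join two allylic partners and invite allylic transposition and loss of the Z geometry, and an olefination of a C13 methyl ketone would give mainly the E isomer. The Z geometry is fixed before the coupling, in 29, which comes from alkyne 27 by hydroxyl-directed trans-hydrometallation and iodination. The forward reaction must hydroborate the vinyl group only and must leave the C6 acetate alone.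

In 26 the acetate sits on the more hindered oxygen and is anti to O7. Removing the acetyl group gives 25, and 25 is traced to ketone 24 because hydride must attack C6 from the open α-face and so places the oxygen β. Opening a 6α,7α-epoxide at C6 from the β-face was rejected: it needs an SN2 trajectory between two axial methyl groups and would lose to opening at allylic C7. Ketone 24 comes from the cis-diol 22 through the 7-silyl ether 23, and 22 from a C6=C7 alkene by syn-dihydroxylation on the α-face. The price is that the two hydroxyls of 22 must be distinguished; the gain is that all ring stereocentres then depend only on the shape set by C5 and C10.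

The vinyl group of 22 is a one-carbon extension of the C11 aldehyde in 21, and 21 is the dihydroxylation product of dienal 20. The order matters. In 20 the only other alkene is the electron-poor, tetrasubstituted C8=C9 bond, so the dihydroxylation is done there; a terminal vinyl group would compete for the oxidant, so the methylenation follows. Dienal 20 is the dehydrogenation product of the saturated aldehyde 19, which with alcohol 18 is the reduced form of the acyl group in 17. This removes the stereocentres C8 and C9 and leaves a cyclohexene with a carbonyl-bearing C9, the pattern of a Diels–Alder adduct.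

In 17 ring B is a cyclohexene with its alkene at C6=C7 and an acyl group on C9. Cutting C5–C10 and C8–C9 opens both rings at once and leads to the acyclic trienoyl imide 16, in which the diene and the enoyl dienophile are joined by the four carbons C1–C4. Building ring B onto a preformed ring A, or ring A onto a preformed ring B, is weighed in the next section. This cut is preferred because one event sets the C5/C10 trans fusion and the absolute configuration, and because the new alkene appears where the two oxygens are needed. Precursor 16 has no ring and only the stereocentre of the auxiliary. The forward reaction must show endo and facial selectivity with a trisubstituted dienophile, and 16 must have defined E geometry at all three alkenes.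

Imide 16 is the N-acyl derivative of auxiliary 14 and acid 13. The C9=C10 alkene of 13 (ester 12) is cut by olefination to methyl ketone 9 and phosphonate 10. This is the one disconnection that is not fully stereoselective, and the minor 2Z ester must be separated. Ketone 9 is unmasked from ketal 8, whose diene is cut at the C6–C7 single bond into iodoalkene 6 and boronate 7, so that each alkene is made with defined geometry. Iodoalkene 6 comes from aldehyde 5 by iodo-olefination. Aldehyde 5 and ester 4 lead back to the C3–C4 bond, made by alkylating enolate 3 of methyl isobutyrate 1 with chloride 2; this installs the quaternary carbon that becomes C4.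

## Roads not taken

Alternative 1: The cut is through C1–C10 and C4–C5, so ring A is annulated onto a ring B bought as the quinone A1. A chiral oxazaborolidinium Lewis acid would catalyse the Diels–Alder reaction of A1 with the spiro-diene A2 to give the cis-fused enedione A3, with C10 quaternary and the cyclopropane as a masked gem-dimethyl group. The merits are real: the absolute configuration comes from a catalyst and not a stoichiometric auxiliary, A3 is reached in very few steps, and ring B arrives with oxygen on C6 and C9. In these three respects this road is better than the chosen plan. For this target, however, A3 has the cis ring fusion, so C5 must be epimerised. The cyclopropane must be hydrogenolysed without touching the alkenes. C9 is a ketone beside the quaternary C10 and must become the alkene carbon that carries the whole C11–C16 chain, and C7 has no oxygen. The correction phase after the cycloaddition is long and less precedented than the steps that follow 17. Against the catalytic economy of this road the chosen plan sets a trans fusion obtained directly, C11 in place from the start, and a C6=C7 alkene at the right carbons.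

Alternative 2: The cut is through C7–C8 and C9–C10, so ring B is built onto a preformed ring A. The siloxydiene A4 and the ynoyl imide A5 would combine under a chiral Lewis acid to give A6, which already holds the tetrasubstituted C8=C9 alkene, C11 and an enol ether at C6. This is the most convergent of the four routes and on paper the shortest. It needs neither the dehydrogenation (step 11) nor the oxidation at C6 (step 15) of the chosen plan, and in this it is clearly better. Its weak point is the cycloaddition itself. The reacting terminus of A4 is a fully substituted ring carbon, the s-cis diene conformer is strained, and a single quaternary stereocentre must be set by a catalyst acting on a linear alkynoyl dienophile, for which precedent is thin. A stepwise Mukaiyama–Michael path is also open to the enol ether. C5 would be set only afterwards by protonation, and the 7α-oxygen must still be introduced beside the C6 ketone. The chosen plan sets against the shorter sequence an intramolecular reaction, which tolerates hindered termini better, and an absolute control element whose geometry is well understood.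

Alternative 3: The cut is through C4–C5 and C9–C10, the biogenetic one. An alkylaluminium dichloride would open the terminal epoxide of A7, the two trisubstituted alkenes would add in turn, and loss of the C9 proton would give the bicyclic hydroxy ester A8. In skeletal economy this road is better than the chosen plan: the whole carbon framework, the trans fusion and the Z side chain appear in one step from an acyclic precursor, whereas the chosen plan needs three further steps for the chain. The weak points are the superfluous 3β-hydroxyl (two steps to remove) and a termination that can give alkene isomers and monocyclic material. Decisive for this target is that ring B emerges without functionality at C6 and C7. The 7α-hydroxyl could be sought by allylic oxidation in competition with C11, C17 and the side-chain alkene, but there is no handle for the hindered C6. The chosen plan pays for its longer chain construction with an alkene exactly at C6=C7.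

Key step: step 9

Remark on the chemistry: the target is taken as the 6β-acetoxy-7α-hydroxy compound on a 5α-H, 10β-CH3 decalin, which is what the (5S,6S,7S,10S) descriptors of the given structure mean. Nor-labdane names below imply (5S,10S), and metal enolates and ate complexes are drawn as ion pairs.

Step 1
Reactants: 1 methyl isobutyrate; 2 2-(3-chloropropyl)-2-methyl-1,3-dioxolane
Product: 4 methyl 2,2-dimethyl-5-(2-methyl-1,3-dioxolan-2-yl)pentanoate, via lithium ester enolate 3 (not isolated)
Conditions: lithium diisopropylamide (LDA), THF, −78 °C; then 2, NaI (0.2 equiv), DMPU, −78 °C → rt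
Reagents that add atoms: none
Why: Alkylation of a lithium ester enolate with a primary halide creates the quaternary carbon (future C4); NaI exchanges chloride for iodide in the flask (Finkelstein) and DMPU accelerates the SN2 step.

Step 2
Reactants: 4 methyl 2,2-dimethyl-5-(2-methyl-1,3-dioxolan-2-yl)pentanoate
Product: 5 2,2-dimethyl-5-(2-methyl-1,3-dioxolan-2-yl)pentanal
Conditions: diisobutylaluminium hydride (DIBAL-H, 1.1 equiv), CH2Cl2, −78 °C; aq. Rochelle salt
Reagents that add atoms: none
Why: Partial reduction of a hindered methyl ester; the neopentyl aluminium hemiacetal should persist at −78 °C and release the aldehyde only on work-up, and the ketal is inert to hydride.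

Step 3
Reactants: 5 2,2-dimethyl-5-(2-methyl-1,3-dioxolan-2-yl)pentanal
Product: 6 2-[(5E)-6-iodo-4,4-dimethylhex-5-en-1-yl]-2-methyl-1,3-dioxolane
Conditions: CHI3 (2 equiv), CrCl2 (6 equiv), THF/dioxane, 0 °C → rt
Reagents that add atoms: iodoform, IC(I)I
Why: Takai iodo-olefination: the geminal dichromium species formed from CHI3 and divalent chromium adds to the non-enolisable aldehyde and eliminates to the E-iodoalkene; the quaternary α-carbon reinforces the E preference.

Step 4
Reactants: 6 2-[(5E)-6-iodo-4,4-dimethylhex-5-en-1-yl]-2-methyl-1,3-dioxolane; 7 4,4,5,5-tetramethyl-2-[(1E)-prop-1-en-1-yl]-1,3,2-dioxaborolane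
Product: 8 2-[(5E,7E)-4,4-dimethylnona-5,7-dien-1-yl]-2-methyl-1,3-dioxolane
Conditions: Pd(PPh3)4 (5 mol%), 2 M aq. NaOH, THF, 50 °C
Reagents that add atoms: none
Why: Suzuki–Miyaura coupling of an alkenyl iodide with an alkenylboronate retains the geometry of both partners, so the (E,E)-diene is obtained without an equilibration; the ketal is stable to aqueous base.

Step 5
Reactants: 8 2-[(5E,7E)-4,4-dimethylnona-5,7-dien-1-yl]-2-methyl-1,3-dioxolane
Product: 9 (7E,9E)-6,6-dimethylundeca-7,9-dien-2-one
Conditions: 1 M aq. HCl, THF, rt
Reagents that add atoms: water, O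
Why: Acid-catalysed hydrolysis of the dioxolane, the carbonyl oxygen coming from water; the unactivated diene should not be protonated by dilute acid at room temperature.

Step 6
Reactants: 9 (7E,9E)-6,6-dimethylundeca-7,9-dien-2-one; 10 triethyl phosphonoacetate
Product: 12 ethyl (2E,8E,10E)-3,7,7-trimethyldodeca-2,8,10-trienoate, via sodium phosphonate carbanion 11 (not isolated)
Conditions: NaH, THF, 0 °C; then 9, 0 → 60 °C; chromatographic removal of the 2Z isomer
Reagents that add atoms: none
Why: Horner–Wadsworth–Emmons olefination of a methyl ketone should favour the 2E ester (longer chain trans to the ester); the minor 2Z isomer is removed because the dienophile geometry is transcribed into the ring fusion in step 9.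

Step 7
Reactants: 12 ethyl (2E,8E,10E)-3,7,7-trimethyldodeca-2,8,10-trienoate
Product: 13 (2E,8E,10E)-3,7,7-trimethyldodeca-2,8,10-trienoic acid
Conditions: LiOH·H2O, THF/MeOH/H2O, 50 °C; then 1 M HCl to pH 3, 0 °C
Reagents that add atoms: lithium hydroxide, [Li+].[OH-]
Why: Saponification by acyl substitution; the β,β-disubstituted enoate does not add hydroxide in a conjugate sense, and brief cold acidification spares the diene.

Step 8
Reactants: 13 (2E,8E,10E)-3,7,7-trimethyldodeca-2,8,10-trienoic acid; 14 (S)-4-benzyl-2-oxazolidinone
Product: 16 (4S)-4-benzyl-3-[(2E,8E,10E)-3,7,7-trimethyldodeca-2,8,10-trienoyl]-1,3-oxazolidin-2-one, via mixed pivalic anhydride 15 (not isolated)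
Conditions: pivaloyl chloride, Et3N, THF, −20 °C; then 14, LiCl, −20 °C → rt
Reagents that add atoms: none
Why: N-Acylation through the mixed anhydride with LiCl/Et3N: the oxazolidinone attacks the less hindered enoyl carbonyl, and the absence of an acid chloride or strong base avoids deconjugation of the β-methyl enoate.

Step 9
Reactants: 16 (4S)-4-benzyl-3-[(2E,8E,10E)-3,7,7-trimethyldodeca-2,8,10-trienoyl]-1,3-oxazolidin-2-one
Product: 17 (4S)-4-benzyl-3-{[(1S,2S,4aS,8aS)-2,5,5,8a-tetramethyl-1,2,4a,5,6,7,8,8a-octahydronaphthalen-1-yl]carbonyl}-1,3-oxazolidin-2-one (trans-fused Δ6 adduct: 5α-H, 10β-CH3, 8β-CH3, 9β-acyl)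
Conditions: Me2AlCl (1.5 equiv), CH2Cl2, −30 → 0 °C
Reagents that add atoms: none
Why: Excess Me2AlCl binds both imide carbonyls as a cationic aluminium chelate with the enoyl group locked s-cis (the β-methyl cis to the carbonyl disfavours s-trans), and the tethered (E,E)-diene adds in a concerted, asynchronous [4+2] cycloaddition in which C5–C10 forms ahead of C8–C9. The closest known reaction type is the Me2AlCl-promoted intramolecular Diels–Alder reaction of (E,E,E)-deca-2,7,9-trienoyl oxazolidinones to trans-fused octalins; the extra β-methyl makes the dienophile trisubstituted but does not change the reaction type. Ring B is closed as the new cyclohexene by the suprafacial [4+2] addition (bonds C5–C10 and C8–C9), and ring A is closed by the same C5–C10 bond across the C1–C4 tether, which folds as a chair helped by the gem-dimethyl carbon next to the diene. The endo transition state (carbonyl under the diene) of the E-dienophile puts C1 and C4 on opposite faces of ring B and so gives the trans fusion (5α-H, 10β-CH3). Suprafacial addition to the E-dienophile places the C9 acyl group cis to the C10 methyl, and the endo mode with the E,E-diene places the C8 methyl cis to the acyl group (8β, 9β). The absolute sense follows from the diene approaching the Cα face of the chelated s-cis imide opposite the benzyl group of the (S)-auxiliary, which corresponds to (5S,10S). The step needs endo and π-facial selectivity and must outrun Lewis-acid-induced ionisation of the diene; the rigid chelate, the short tether and the E geometry fixed in steps 3, 4 and 6 secure the first two, and low temperature with the entropic advantage of the intramolecular reaction the third. C8 and C9 cease to be stereocentres in step 11, so only the C5/C10 relationship has to be perfect.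

Step 10
Reactants: 17 (4S)-4-benzyl-3-{[(1S,2S,4aS,8aS)-2,5,5,8a-tetramethyl-1,2,4a,5,6,7,8,8a-octahydronaphthalen-1-yl]carbonyl}-1,3-oxazolidin-2-one
Product: 18 [(1S,2S,4aS,8aS)-2,5,5,8a-tetramethyl-1,2,4a,5,6,7,8,8a-octahydronaphthalen-1-yl]methanol (9β-CH2OH, 8β-CH3, Δ6)
Conditions: LiBH4 (2 equiv), H2O (1.1 equiv), Et2O, 0 °C → rt
Reagents that add atoms: none
Why: Reductive cleavage of the N-acyl oxazolidinone: lithium-activated hydride attacks the exocyclic carbonyl and gives the primary alcohol with release of auxiliary 14; the alkene is untouched.

Step 11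
Reactants: 18 [(1S,2S,4aS,8aS)-2,5,5,8a-tetramethyl-1,2,4a,5,6,7,8,8a-octahydronaphthalen-1-yl]methanol
Product: 20 (4aS,8aS)-2,5,5,8a-tetramethyl-4a,5,6,7,8,8a-hexahydronaphthalene-1-carbaldehyde (12,13,14,15,16-pentanorlabda-6,8-dien-11-al), via saturated aldehyde 19 (not isolated)
Conditions: IBX (3.5 equiv), DMSO/fluorobenzene 1:2, rt then 75 °C
Reagents that add atoms: none
Why: IBX oxidises the primary alcohol to aldehyde 19 and, on heating, dehydrogenates it through its enol (IBX dehydrogenation of carbonyl compounds). C10 is quaternary, so only the allylic H-8 can be lost, and the product is the tetrasubstituted enal conjugated with C6=C7, which cannot be oxidised further.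

Step 12
Reactants: 20 (4aS,8aS)-2,5,5,8a-tetramethyl-4a,5,6,7,8,8a-hexahydronaphthalene-1-carbaldehyde
Product: 21 6α,7α-dihydroxy-12,13,14,15,16-pentanorlabd-8-en-11-al
Conditions: OsO4 (5 mol%), N-methylmorpholine N-oxide (1.5 equiv), acetone/H2O 8:1, 0 °C → rt
Reagents that add atoms: osmium tetroxide (catalytic oxygen carrier), O=[Os](=O)(=O)=O; N-methylmorpholine N-oxide, C[N+]1([O-])CCOCC1; water, O
Why: Upjohn syn-dihydroxylation: the oxidant takes the electron-rich distal C6=C7 bond of the dienal and not the electron-poor tetrasubstituted C8=C9 bond, and approaches from the α-face because C19 and C20 cover the β-face; this sets 6α-OH and 7α-OH.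

Step 13
Reactants: 21 6α,7α-dihydroxy-12,13,14,15,16-pentanorlabd-8-en-11-al
Product: 22 13,14,15,16-tetranorlabda-8,11-diene-6α,7α-diol
Conditions: Ph3PCH3Br (4 equiv), KOtBu (3.8 equiv), THF, 0 °C; then 21, 0 °C → rt
Reagents that add atoms: methyltriphenylphosphonium bromide, C[P+](c1ccccc1)(c1ccccc1)c1ccccc1.[Br-]
Why: Wittig methylenation of a hindered enal, with excess ylide to absorb the two hydroxyl protons. It follows the dihydroxylation so that the vinyl group does not compete for the oxidant, and precedes silylation so that no 1,2-silyl shift can occur under base.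

Step 14
Reactants: 22 13,14,15,16-tetranorlabda-8,11-diene-6α,7α-diol
Product: 23 7α-(tert-butyldimethylsilyloxy)-13,14,15,16-tetranorlabda-8,11-dien-6α-ol
Conditions: TBSCl (1.1 equiv), imidazole (2.5 equiv), DMF, 0 °C
Reagents that add atoms: tert-butyldimethylsilyl chloride, CC(C)(C)[Si](C)(C)Cl
Why: Monosilylation with a bulky chlorosilane should take the pseudoaxial allylic 7α-hydroxyl, which is flanked by sp2 C8; the equatorial 6α-hydroxyl is in a syn-pentane relationship with the equatorial C18 methyl and adjoins the neopentyl C5.

Step 15
Reactants: 23 7α-(tert-butyldimethylsilyloxy)-13,14,15,16-tetranorlabda-8,11-dien-6α-ol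
Product: 24 7α-(tert-butyldimethylsilyloxy)-13,14,15,16-tetranorlabda-8,11-dien-6-one
Conditions: Dess–Martin periodinane (1.5 equiv), CH2Cl2, 0 °C → rt
Reagents that add atoms: none
Why: Dess–Martin oxidation under near-neutral conditions, chosen so that neither C7 (α to the ketone and allylic) nor C5 enolises; the ketone is taken on without delay.

Step 16
Reactants: 24 7α-(tert-butyldimethylsilyloxy)-13,14,15,16-tetranorlabda-8,11-dien-6-one
Product: 25 7α-(tert-butyldimethylsilyloxy)-13,14,15,16-tetranorlabda-8,11-dien-6β-ol
Conditions: LiAlH4 (1.5 equiv), Et2O, −78 → −20 °C; aq. Rochelle salt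
Reagents that add atoms: none
Why: Hydride adds to the C6 carbonyl from the α-face because the β-face is closed by the two syn-axial methyls C19 and C20, giving the axial 6β-alcohol, as in reductions of 6-oxo steroids and labdanes; the low temperature keeps reduction ahead of enolisation.

Step 17
Reactants: 25 7α-(tert-butyldimethylsilyloxy)-13,14,15,16-tetranorlabda-8,11-dien-6β-ol
Product: 26 6β-acetoxy-7α-(tert-butyldimethylsilyloxy)-13,14,15,16-tetranorlabda-8,11-diene
Conditions: Ac2O (10 equiv), DMAP (2 equiv), pyridine, 60 °C
Reagents that add atoms: acetic anhydride, CC(=O)OC(C)=O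
Why: DMAP-catalysed acylation of a strongly hindered axial alcohol needs forcing conditions; the only other hydroxyl is silylated, and the trans-diaxial arrangement of O6 and O7 rules out silyl or acyl migration.

Step 18
Reactants: 27 but-2-yn-1-ol
Product: 29 (2Z)-3-iodobut-2-en-1-ol, via cyclic vinylalanate 28 (not isolated)
Conditions: NaAlH2(OCH2CH2OMe)2 (Red-Al, 1.5 equiv), Et2O, 0 °C → rt; then I2, −78 → 0 °C
Reagents that add atoms: iodine, II
Why: The propargylic alkoxyaluminate delivers hydride to C2 in a trans-hydroalumination and leaves aluminium on C3 in the five-membered alanate 28; iodinolysis of the C–Al bond with retention puts iodine cis to CH2OH, the Z geometry.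

Step 19
Reactants: 29 (2Z)-3-iodobut-2-en-1-ol
Product: 30 tert-butyl{[(2Z)-3-iodobut-2-en-1-yl]oxy}dimethylsilane
Conditions: TBSCl, imidazole, CH2Cl2, rt
Reagents that add atoms: tert-butyldimethylsilyl chloride, CC(C)(C)[Si](C)(C)Cl
Why: Standard silylation of a primary alcohol; the protecting group matches that on O7, so both are removed together at the end.

Step 20
Reactants: 26 6β-acetoxy-7α-(tert-butyldimethylsilyloxy)-13,14,15,16-tetranorlabda-8,11-diene; 30 tert-butyl{[(2Z)-3-iodobut-2-en-1-yl]oxy}dimethylsilane
Product: 32 (13Z)-6β-acetoxy-7α,15-bis(tert-butyldimethylsilyloxy)labda-8,13-diene, via B-alkyl-9-BBN borane 31 (not isolated)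
Conditions: 9-BBN (1.5 equiv), THF, 0 °C → rt; then 30, Pd(dppf)Cl2 (5 mol%; dppf = 1,1'-bis(diphenylphosphino)ferrocene), AsPh3 (5 mol%), Cs2CO3 (3 equiv), DMF/H2O, rt
Reagents that add atoms: none
Why: 9-BBN adds to the monosubstituted C11=C12 bond with boron on the terminal C12, while the tetrasubstituted C8=C9 bond is inert. B-alkyl Suzuki–Miyaura coupling retains the geometry of the vinyl iodide, so C13=C14 stays Z; the hindered axial acetate should withstand aqueous carbonate at room temperature.

Step 21
Reactants: 32 (13Z)-6β-acetoxy-7α,15-bis(tert-butyldimethylsilyloxy)labda-8,13-diene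
Product: 33 (13Z)-6β-acetoxylabda-8,13-diene-7α,15-diol
Conditions: HF·pyridine, pyridine, THF, 0 °C → rt
Reagents that add atoms: none
Why: Fluoride-driven cleavage of both silyl ethers; the pyridine-buffered reagent is not basic enough to hydrolyse the acetate and not acidic enough to ionise the allylic C7–O bond.

Compound list

1 | methyl isobutyrate | COC(=O)C(C)C | starting material
2 | 2-(3-chloropropyl)-2-methyl-1,3-dioxolane | CC1(CCCCl)OCCO1 | starting material
3 | lithium enolate of methyl isobutyrate | [Li+].COC([O-])=C(C)C | intermediate
4 | methyl 2,2-dimethyl-5-(2-methyl-1,3-dioxolan-2-yl)pentanoate | COC(=O)C(C)(C)CCCC1(C)OCCO1 | intermediate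
5 | 2,2-dimethyl-5-(2-methyl-1,3-dioxolan-2-yl)pentanal | O=CC(C)(C)CCCC1(C)OCCO1 | intermediate
6 | 2-[(5E)-6-iodo-4,4-dimethylhex-5-en-1-yl]-2-methyl-1,3-dioxolane | I/C=C/C(C)(C)CCCC1(C)OCCO1 | intermediate
7 | 4,4,5,5-tetramethyl-2-[(1E)-prop-1-en-1-yl]-1,3,2-dioxaborolane | C/C=C/B1OC(C)(C)C(C)(C)O1 | starting material
8 | 2-[(5E,7E)-4,4-dimethylnona-5,7-dien-1-yl]-2-methyl-1,3-dioxolane | C/C=C/C=C/C(C)(C)CCCC1(C)OCCO1 | intermediate
9 | (7E,9E)-6,6-dimethylundeca-7,9-dien-2-one | C/C=C/C=C/C(C)(C)CCCC(C)=O | intermediate
10 | triethyl phosphonoacetate | CCOC(=O)CP(=O)(OCC)OCC | starting material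
11 | sodium salt of triethyl phosphonoacetate | [Na+].CCOC(=O)[CH-]P(=O)(OCC)OCC | intermediate
12 | ethyl (2E,8E,10E)-3,7,7-trimethyldodeca-2,8,10-trienoate | C/C=C/C=C/C(C)(C)CCC/C(C)=C/C(=O)OCC | intermediate
13 | (2E,8E,10E)-3,7,7-trimethyldodeca-2,8,10-trienoic acid | C/C=C/C=C/C(C)(C)CCC/C(C)=C/C(=O)O | intermediate
14 | (S)-4-benzyl-2-oxazolidinone | O=C1N[C@@H](Cc2ccccc2)CO1 | starting material
15 | (2E,8E,10E)-3,7,7-trimethyldodeca-2,8,10-trienoic pivalic anhydride | C/C=C/C=C/C(C)(C)CCC/C(C)=C/C(=O)OC(=O)C(C)(C)C | intermediate
16 | (4S)-4-benzyl-3-[(2E,8E,10E)-3,7,7-trimethyldodeca-2,8,10-trienoyl]-1,3-oxazolidin-2-one | C/C=C/C=C/C(C)(C)CCC/C(C)=C/C(=O)N1[C@@H](Cc2ccccc2)COC1=O | intermediate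
17 | (4S)-4-benzyl-3-{[(1S,2S,4aS,8aS)-2,5,5,8a-tetramethyl-1,2,4a,5,6,7,8,8a-octahydronaphthalen-1-yl]carbonyl}-1,3-oxazolidin-2-one | O=C(N1[C@@H](Cc2ccccc2)COC1=O)[C@H]3[C@@H](C)C=C[C@H]4C(C)(C)CCC[C@]34C | intermediate
18 | [(1S,2S,4aS,8aS)-2,5,5,8a-tetramethyl-1,2,4a,5,6,7,8,8a-octahydronaphthalen-1-yl]methanol | OC[C@H]1[C@@H](C)C=C[C@H]2C(C)(C)CCC[C@]12C | intermediate
19 | (1S,2S,4aS,8aS)-2,5,5,8a-tetramethyl-1,2,4a,5,6,7,8,8a-octahydronaphthalene-1-carbaldehyde | O=C[C@H]1[C@@H](C)C=C[C@H]2C(C)(C)CCC[C@]12C | intermediate
20 | (4aS,8aS)-2,5,5,8a-tetramethyl-4a,5,6,7,8,8a-hexahydronaphthalene-1-carbaldehyde | O=CC1=C(C)C=C[C@H]2C(C)(C)CCC[C@]12C | intermediate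
21 | 6α,7α-dihydroxy-12,13,14,15,16-pentanorlabd-8-en-11-al | O[C@H]1[C@@H](O)C(C)=C(C=O)[C@@]2(C)CCCC(C)(C)[C@H]12 | intermediate
22 | 13,14,15,16-tetranorlabda-8,11-diene-6α,7α-diol | O[C@H]1[C@@H](O)C(C)=C(C=C)[C@@]2(C)CCCC(C)(C)[C@H]12 | intermediate
23 | 7α-(tert-butyldimethylsilyloxy)-13,14,15,16-tetranorlabda-8,11-dien-6α-ol | O[C@H]1[C@@H](O[Si](C)(C)C(C)(C)C)C(C)=C(C=C)[C@@]2(C)CCCC(C)(C)[C@H]12 | intermediate
24 | 7α-(tert-butyldimethylsilyloxy)-13,14,15,16-tetranorlabda-8,11-dien-6-one | O=C1[C@@H](O[Si](C)(C)C(C)(C)C)C(C)=C(C=C)[C@@]2(C)CCCC(C)(C)[C@H]12 | intermediate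
25 | 7α-(tert-butyldimethylsilyloxy)-13,14,15,16-tetranorlabda-8,11-dien-6β-ol | O[C@@H]1[C@@H](O[Si](C)(C)C(C)(C)C)C(C)=C(C=C)[C@@]2(C)CCCC(C)(C)[C@H]12 | intermediate
26 | 6β-acetoxy-7α-(tert-butyldimethylsilyloxy)-13,14,15,16-tetranorlabda-8,11-diene | CC(=O)O[C@@H]1[C@@H](O[Si](C)(C)C(C)(C)C)C(C)=C(C=C)[C@@]2(C)CCCC(C)(C)[C@H]12 | intermediate
27 | but-2-yn-1-ol | CC#CCO | starting material
28 | cyclic sodium alkoxy(vinyl)alanate of but-2-en-1-ol (Al bonded to O1 and C3, two 2-methoxyethoxy ligands) | [Na+].COCCO[Al-]1(OCCOC)OCC=C1C | intermediate
29 | (2Z)-3-iodobut-2-en-1-ol | C/C(I)=C/CO | intermediate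
30 | tert-butyl{[(2Z)-3-iodobut-2-en-1-yl]oxy}dimethylsilane | C/C(I)=C/CO[Si](C)(C)C(C)(C)C | intermediate
31 | 6β-acetoxy-12-(9-borabicyclo[3.3.1]nonan-9-yl)-7α-(tert-butyldimethylsilyloxy)-13,14,15,16-tetranorlabd-8-ene | CC(=O)O[C@@H]1[C@@H](O[Si](C)(C)C(C)(C)C)C(C)=C(CCB3C4CCCC3CCC4)[C@@]2(C)CCCC(C)(C)[C@H]12 | intermediate
32 | (13Z)-6β-acetoxy-7α,15-bis(tert-butyldimethylsilyloxy)labda-8,13-diene | CC(=O)O[C@@H]1[C@@H](O[Si](C)(C)C(C)(C)C)C(C)=C(CC/C(C)=C\CO[Si](C)(C)C(C)(C)C)[C@@]2(C)CCCC(C)(C)[C@H]12 | intermediate
33 | (13Z)-6β-acetoxylabda-8,13-diene-7α,15-diol, (5S,6S,7S,10S) (CNP0183298.2) | CC(=O)O[C@@H]1[C@@H](O)C(C)=C(CC/C(C)=C\CO)[C@@]2(C)CCCC(C)(C)[C@H]12 | target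

Total step count: 21 steps. Longest linear sequence: 19 steps (steps 1–17, 20 and 21, from methyl isobutyrate); steps 18 and 19 prepare the side-chain fragment.

Steps least certain to work

Step 9 (key step). The trisubstituted, β,β-dialkyl enoyl imide may add too slowly at the temperatures where the aluminium chelate is well behaved. On warming, ionisation at the tertiary β-carbon, Lewis-acid-induced oligomerisation or isomerisation of the diene, or a stepwise cationic closure with loss of endo and facial selectivity would compete. The fallback moves the source of asymmetry from the auxiliary to the catalyst and avoids chloroaluminate and protic acid. It sets out from acid 13, which is converted through anhydride 15 with 1,3-oxazolidin-2-one (LiCl, Et3N) into the achiral imide 3-[(2E,8E,10E)-3,7,7-trimethyldodeca-2,8,10-trienoyl]-1,3-oxazolidin-2-one F1. F1 is cyclised with the bis(oxazoline) complex of divalent copper, [Cu((R,R)-t-Bu-box)](SbF6)2 (10 mol%, CH2Cl2, rt), a known catalyst type for intramolecular Diels–Alder reactions of trienoyl oxazolidinones that holds both carbonyls in a square-planar chelate. The (R,R) ligand is named because its tert-butyl group is expected to cover the Cα face that the benzyl group covers in 16. The product, 3-{[(1S,2S,4aS,8aS)-2,5,5,8a-tetramethyl-1,2,4a,5,6,7,8,8a-octahydronaphthalen-1-yl]carbonyl}-1,3-oxazolidin-2-one F2, is reduced with LiBH4 and the route is rejoined at alcohol 18.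

Step 14. Poor site selectivity is the likely failure: silylation at the 6α-hydroxyl or at both hydroxyls, because the difference in hindrance between the equatorial neopentyl-type alcohol and the pseudoaxial allylic alcohol is a matter of judgement. The fallback replaces steric discrimination by stereoelectronic control and sets out from diol 22. Trimethyl orthoacetate with catalytic camphorsulfonic acid gives the cyclic orthoacetate F3 (6α,7α-O-(1-methoxyethylidene) derivative of 22). Mild aqueous acetic acid opens F3 to the axial ester, 7α-acetoxy-13,14,15,16-tetranorlabda-8,11-dien-6α-ol F4, as cyclic orthoesters of cis-diols on six-membered rings generally do. Dess–Martin oxidation gives 7α-acetoxy-13,14,15,16-tetranorlabda-8,11-dien-6-one F5. LiAlH4 then reduces the ketone from the α-face and removes the acetate, giving 13,14,15,16-tetranorlabda-8,11-diene-6β,7α-diol F6. In F6 the 6β-hydroxyl lies between two axial methyls, so TBSCl/imidazole should silylate only O7, and the route is rejoined at 25.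

Step 11. The hindered α-branched aldehyde may enolise toward IBX too slowly, so that the reaction stops at 19 or, on prolonged heating, turns to unselective allylic oxidation. The fallback separates oxidation from dehydrogenation and sets out from alcohol 18. Dess–Martin oxidation gives aldehyde 19, now isolated. TMSOTf/Et3N converts it into the trimethylsilyl enol ether F7 (mixture of enol ether geometries). Pd(OAc)2 (1 equiv, MeCN, rt; Saegusa–Ito oxidation with divalent palladium) places palladium on C9 from the open α-face, syn to H-8, and β-hydride elimination returns the route at dienal 20.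

Step 10. Hydride may attack the ring carbonyl of the oxazolidinone (endocyclic cleavage to a hydroxyethyl amide), because the exocyclic carbonyl is flanked by the quaternary C10 and the C8 methine. The fallback uses the smaller, more nucleophilic hydroperoxide and sets out from imide 17. LiOH/H2O2 (THF/H2O, 0 °C; Na2SO3 quench, then HCl) gives (1S,2S,4aS,8aS)-2,5,5,8a-tetramethyl-1,2,4a,5,6,7,8,8a-octahydronaphthalene-1-carboxylic acid F8 with recovery of 14. LiAlH4 in THF reduces F8 and the route is rejoined at alcohol 18.

Further compounds

F1 | step 9 | 3-[(2E,8E,10E)-3,7,7-trimethyldodeca-2,8,10-trienoyl]-1,3-oxazolidin-2-one | C/C=C/C=C/C(C)(C)CCC/C(C)=C/C(=O)N1CCOC1=O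
F2 | step 9 | 3-{[(1S,2S,4aS,8aS)-2,5,5,8a-tetramethyl-1,2,4a,5,6,7,8,8a-octahydronaphthalen-1-yl]carbonyl}-1,3-oxazolidin-2-one | O=C(N1CCOC1=O)[C@H]3[C@@H](C)C=C[C@H]4C(C)(C)CCC[C@]34C
F3 | step 14 | cyclic methyl orthoacetate of 22 (6α,7α-O-(1-methoxyethylidene)-13,14,15,16-tetranorlabda-8,11-diene-6α,7α-diol, both configurations at the orthoester carbon) | COC3(C)O[C@H]1[C@@H](O3)C(C)=C(C=C)[C@@]2(C)CCCC(C)(C)[C@H]12
F4 | step 14 | 7α-acetoxy-13,14,15,16-tetranorlabda-8,11-dien-6α-ol | O[C@H]1[C@@H](OC(C)=O)C(C)=C(C=C)[C@@]2(C)CCCC(C)(C)[C@H]12
F5 | step 14 | 7α-acetoxy-13,14,15,16-tetranorlabda-8,11-dien-6-one | O=C1[C@@H](OC(C)=O)C(C)=C(C=C)[C@@]2(C)CCCC(C)(C)[C@H]12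
F6 | step 14 | 13,14,15,16-tetranorlabda-8,11-diene-6β,7α-diol | O[C@@H]1[C@@H](O)C(C)=C(C=C)[C@@]2(C)CCCC(C)(C)[C@H]12
F7 | step 11 | trimethylsilyl enol ether of 19 (trimethyl{[(2S,4aS,8aS)-2,5,5,8a-tetramethyl-2,4a,5,6,7,8-hexahydronaphthalen-1(8aH)-ylidene]methoxy}silane, E/Z mixture) | C[Si](C)(C)OC=C1[C@@H](C)C=C[C@H]2C(C)(C)CCC[C@]12C
F8 | step 10 | (1S,2S,4aS,8aS)-2,5,5,8a-tetramethyl-1,2,4a,5,6,7,8,8a-octahydronaphthalene-1-carboxylic acid | OC(=O)[C@H]1[C@@H](C)C=C[C@H]2C(C)(C)CCC[C@]12C
A1 | alternative 1 | 2,6-dimethyl-1,4-benzoquinone | CC1=CC(=O)C=C(C)C1=O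
A2 | alternative 1 | allylidenecyclopropane (prop-2-en-1-ylidenecyclopropane) | C=CC=C1CC1
A3 | alternative 1 | cis-fused spirocyclopropyl enedione adduct (10S) | CC1=CC(=O)[C@@H]2C3(CC3)C=CC[C@]2(C)C1=O
A4 | alternative 2 | trimethyl{[1-(2,6,6-trimethylcyclohex-1-en-1-yl)ethenyl]oxy}silane | C=C(O[Si](C)(C)C)C1=C(C)CCCC1(C)C
A5 | alternative 2 | 3-(but-2-ynoyl)-1,3-oxazolidin-2-one | CC#CC(=O)N1CCOC1=O
A6 | alternative 2 | (10S) ring B silyl dienol ether adduct with C8 methyl and C9 acyl imide | CC1=C(C(=O)N2CCOC2=O)[C@@]3(C)CCCC(C)(C)C3=C(O[Si](C)(C)C)C1
A7 | alternative 3 | methyl (2Z,6E,10E,14S)-14,15-epoxy-3,7,11,15-tetramethylhexadeca-2,6,10-trienoate | COC(=O)/C=C(C)\CC/C=C(C)/CC/C=C(C)/CC[C@@H]1OC1(C)C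
A8 | alternative 3 | methyl (13Z)-3β-hydroxylabda-8,13-dien-15-oate | CC1=C(CC/C(C)=C\C(=O)OC)[C@@]2(C)CC[C@H](O)C(C)(C)[C@@H]2CC1
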